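The route rests on cutting two bonds at neighbouring cyclopentane carbons: the ring CH–CH2(aryl) bond and the C–CH3 bond of the tertiary carbinol. One operation forms both: the methyl boronate complex of an (S)-3-isopropenylcyclopent-1-enyl pinacol boronate is captured at its ring CH by a trialkoxybenzyl electrophile while methyl shifts from boron to carbon, anti across the C=C. The step exploits the vicinal pattern C(CH3)(OH)–CH(CH2Ar) of the five-membered ring (CH3 trans, OH cis to the CH2 link), the boron being exchanged for OH with retention, and the allylic isopropenyl-bearing CH directs the facial attack. Acyl group and the C(CH3)(prenyl) centre of the six-membered ring follow.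

Key step: step 6

Assumption: N-methoxy-N,3-dimethylbutanamide (17) and prenyl acetate (21) are treated as catalogue reagents, and the ligands written in steps 1 and 10 stand for whichever antipode delivers the stated configuration, to be fixed by correlation on the first run.

Step 1
Reactants: 1 cyclopent-2-en-1-one; 2 isopropenylmagnesium bromide
Product: 4 (3S)-3-(prop-1-en-2-yl)cyclopent-1-en-1-yl trifluoromethanesulfonate, via bromomagnesium enolate 3 (not isolated)
Conditions: 2 (1.2 equiv), CuBr·SMe2 (5 mol%), Josiphos-type ferrocenyl diphosphine (6 mol%), t-BuOMe, −78 °C; then N-(5-chloropyridin-2-yl)triflimide, THF, −78 °C → rt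
Reagents that add atoms: N-(5-chloropyridin-2-yl)-1,1,1-trifluoro-N-(trifluoromethylsulfonyl)methanesulfonamide, FC(F)(F)S(=O)(=O)N(c1ccc(Cl)cn1)S(=O)(=O)C(F)(F)F
Why: Copper-catalysed asymmetric conjugate addition of a Grignard reagent to a cyclic enone, in which the chiral diphosphine–copper complex selects the enone face and sets the (S) centre, leaves a magnesium enolate with its C=C only between C1 and C2, so that O-triflation gives the 3-substituted alkenyl triflate as a single regioisomer, something enolisation of the free ketone could not secure.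

Step 2
Reactants: 4 (3S)-3-(prop-1-en-2-yl)cyclopent-1-en-1-yl trifluoromethanesulfonate; 5 bis(pinacolato)diboron
Product: 6 4,4,5,5-tetramethyl-2-[(3S)-3-(prop-1-en-2-yl)cyclopent-1-en-1-yl]-1,3,2-dioxaborolane
Conditions: PdCl2(PPh3)2 (3 mol%), PPh3 (6 mol%), KOPh (1.5 equiv), toluene, 50 °C
Reagents that add atoms: none
Why: Miyaura borylation of an alkenyl triflate (oxidative addition to Pd(0), phenoxide-assisted transmetalation from the diboron, reductive elimination) replaces OTf by Bpin without moving the C=C, and the weak base and mild temperature should spare the doubly allylic C–H of the stereocentre.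

Step 3
Reactants: 7 2,4,6-trihydroxytoluene
Product: 8 1,3,5-tris(methoxymethoxy)-2-methylbenzene
Conditions: MOMCl (4 equiv), i-Pr2NEt (5 equiv), CH2Cl2, 0 °C → rt
Reagents that add atoms: chloromethyl methyl ether, COCCl
Why: Williamson-type O-alkylation of the three phenols with MOMCl under amine base gives acetal ethers that survive organolithiums and alkaline peroxide, direct the ortho-lithiations of steps 4 and 8 and stabilise the benzylic cation needed in step 6.

Step 4
Reactants: 8 1,3,5-tris(methoxymethoxy)-2-methylbenzene
Product: 10 [3-methyl-2,4,6-tris(methoxymethoxy)phenyl]methanol, via aryllithium 9 (not isolated)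
Conditions: n-BuLi (1.1 equiv), TMEDA, THF, 0 °C; then (CH2O)n, 0 °C → rt; H2O
Reagents that add atoms: paraformaldehyde (as formaldehyde), C=O
Why: Directed ortho-metalation removes one of the two symmetry-equivalent ring protons, each flanked by two OMOM groups and kinetically far more acidic than the aryl methyl group, and the aryllithium adds to formaldehyde to give the benzylic alcohol without a separate formylation–reduction pair.

Step 5
Reactants: 10 [3-methyl-2,4,6-tris(methoxymethoxy)phenyl]methanol
Product: 12 3-methyl-2,4,6-tris(methoxymethoxy)benzyl bromide, via benzylic mesylate 11 (not isolated)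
Conditions: Ms2O, Et3N, LiBr, THF, −40 → −10 °C; cold filtration under argon, used at once
Reagents that add atoms: lithium bromide, [Li+].[Br-]
Why: Mesylation followed by bromide displacement (an SN1-like substitution at a benzylic carbon activated by three ortho/para alkoxy groups) runs under base-buffered conditions that keep the MOM acetals intact, and because bromide is present from the start the labile electrophile is formed without acid and consumed before it can condense with itself.

Step 6
Reactants: 6 4,4,5,5-tetramethyl-2-[(3S)-3-(prop-1-en-2-yl)cyclopent-1-en-1-yl]-1,3,2-dioxaborolane; 13 methyllithium; 12 3-methyl-2,4,6-tris(methoxymethoxy)benzyl bromide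
Product: 15 2-[(1R,2R,3S)-1-methyl-2-{[3-methyl-2,4,6-tris(methoxymethoxy)phenyl]methyl}-3-(prop-1-en-2-yl)cyclopentyl]-4,4,5,5-tetramethyl-1,3,2-dioxaborolane, via lithium methylboronate complex 14 (not isolated)
Conditions: 13 (1.0 equiv), THF, −78 °C, 30 min; then 12 (1.2 equiv) in THF–MeCN, −78 °C → rt
Reagents that add atoms: none
Why: Methyllithium adds to the trigonal boron of 6 to give boronate complex 14, whose electron-rich C=C attacks the ionising, trialkoxy-stabilised benzylic bromide 12 with its ring CH carbon (C2) while the methyl group shifts from boron to C1 antiperiplanar to the new bond, so that the CH–CH2Ar and C–CH3 bonds form in a single stereospecific 1,2-metallate rearrangement with loss of LiBr. The closest known reaction type is the electrophile-induced 1,2-migration (three-component coupling) of cyclic alkenyl boronate complexes with stabilised carbenium-type electrophiles; the benzylic halide is a new member of that electrophile class, and no ring is closed. The CH stereocentre (C2) is controlled by the existing allylic centre C3, whose isopropenyl group shields one face of the cyclopentene so that the benzyl group enters trans to it. The quaternary stereocentre (C1) is controlled by the anti course of the migration, which puts CH3 trans and boron cis to the benzyl group. The step needs chemoselectivity for the boronate C=C over the isopropenyl C=C and for carbon over pinacol oxygen, secured because the ate-complex alkene is by far the strongest nucleophile present, no free methyllithium remains when 12 is added, and a polar co-solvent favours ion-pair capture at carbon.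

Step 7
Reactants: 15 2-[(1R,2R,3S)-1-methyl-2-{[3-methyl-2,4,6-tris(methoxymethoxy)phenyl]methyl}-3-(prop-1-en-2-yl)cyclopentyl]-4,4,5,5-tetramethyl-1,3,2-dioxaborolane
Product: 16 (1S,2R,3S)-1-methyl-2-{[3-methyl-2,4,6-tris(methoxymethoxy)phenyl]methyl}-3-(prop-1-en-2-yl)cyclopentan-1-ol
Conditions: 30% H2O2, 2 M NaOH, THF, 0 °C → rt
Reagents that add atoms: hydrogen peroxide, OO
Why: Alkaline hydrogen peroxide oxidation of the tertiary pinacol boronate proceeds by hydroperoxide addition to boron and a 1,2-shift of the ring carbon from B to O with retention, so the hydroxyl stays cis to the CH2Ar group, while MOM ethers and the isopropenyl group are inert.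

Step 8
Reactants: 16 (1S,2R,3S)-1-methyl-2-{[3-methyl-2,4,6-tris(methoxymethoxy)phenyl]methyl}-3-(prop-1-en-2-yl)cyclopentan-1-ol; 17 N-methoxy-N,3-dimethylbutanamide
Product: 19 1-[3-{[(1R,2S,5S)-2-hydroxy-2-methyl-5-(prop-1-en-2-yl)cyclopentyl]methyl}-2,4,6-tris(methoxymethoxy)-5-methylphenyl]-3-methylbutan-1-one, via dilithiated intermediate 18 (not isolated)
Conditions: n-BuLi (2.3 equiv), TMEDA, THF, 0 °C; then 17 (1.5 equiv), −78 °C → rt; H2O
Reagents that add atoms: none
Why: After deprotonation of the tertiary alcohol, directed ortho-metalation takes the only remaining ring proton (between two OMOM groups) and the aryllithium is acylated by the N-methoxy-N-methyl amide through a chelated tetrahedral adduct that stops at the ketone, which avoids a Lewis-acid Friedel–Crafts acylation that the tertiary alcohol and the isopropenyl group would not tolerate.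

Step 9
Reactants: 19 1-[3-{[(1R,2S,5S)-2-hydroxy-2-methyl-5-(prop-1-en-2-yl)cyclopentyl]methyl}-2,4,6-tris(methoxymethoxy)-5-methylphenyl]-3-methylbutan-1-one
Product: 20 1-[3-{[(1R,2S,5S)-2-hydroxy-2-methyl-5-(prop-1-en-2-yl)cyclopentyl]methyl}-2,4,6-trihydroxy-5-methylphenyl]-3-methylbutan-1-one
Conditions: HCl (ca. 0.5 M in MeOH), MeOH/THF, 0 °C → rt, under argon
Reagents that add atoms: none
Why: Acid-catalysed acetal exchange with methanol cleaves the three aryl MOM ethers as dimethoxymethane under dilute, cold conditions chosen so that the tertiary alcohol is not ionised towards dehydration or ether formation with the neighbouring phenol.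

Step 10
Reactants: 20 1-[3-{[(1R,2S,5S)-2-hydroxy-2-methyl-5-(prop-1-en-2-yl)cyclopentyl]methyl}-2,4,6-trihydroxy-5-methylphenyl]-3-methylbutan-1-one; 21 prenyl acetate
Product: 22 (6S)-3,5-dihydroxy-4-{[(1R,2S,5S)-2-hydroxy-2-methyl-5-(prop-1-en-2-yl)cyclopentyl]methyl}-6-methyl-2-(3-methylbutanoyl)-6-(3-methylbut-2-en-1-yl)cyclohexa-2,4-dien-1-one (CNP0139230.1)
Conditions: 21 (1.1 equiv), Pd2(dba)3·CHCl3 (2.5 mol%), (R,R)-N,N′-(cyclohexane-1,2-diyl)bis[2-(diphenylphosphino)benzamide] (7.5 mol%), Et3N (1.2 equiv), degassed THF, 0 °C → rt
Reagents that add atoms: none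
Why: Palladium-catalysed asymmetric allylic alkylation (Tsuji–Trost reaction) run as an alkylative dearomatisation: the phloroglucinolate attacks the unsubstituted terminus of the π-prenyl–palladium complex through its methyl-bearing ring carbon, the less hindered of the two alkylated positions, O-prenyl ethers are re-ionised by Pd(0) so that the C-alkylated trione accumulates, and the chiral ligand rather than the remote cyclopentane centres selects the face and sets the (6S) quaternary centre.

Compound list

1 | cyclopent-2-en-1-one | O=C1C=CCC1 | starting material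
2 | isopropenylmagnesium bromide | C=C(C)[Mg]Br | starting material
3 | bromomagnesium (3S)-3-(prop-1-en-2-yl)cyclopent-1-en-1-olate | C=C(C)[C@H]1CCC(O[Mg]Br)=C1 | intermediate
4 | (3S)-3-(prop-1-en-2-yl)cyclopent-1-en-1-yl trifluoromethanesulfonate | C=C(C)[C@H]1CCC(OS(=O)(=O)C(F)(F)F)=C1 | intermediate
5 | bis(pinacolato)diboron | CC1(C)OB(OC1(C)C)B1OC(C)(C)C(C)(C)O1 | starting material
6 | 4,4,5,5-tetramethyl-2-[(3S)-3-(prop-1-en-2-yl)cyclopent-1-en-1-yl]-1,3,2-dioxaborolane | C=C(C)[C@H]1CCC(B2OC(C)(C)C(C)(C)O2)=C1 | intermediate
7 | 2,4,6-trihydroxytoluene | Cc1c(O)cc(O)cc1O | starting material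
8 | 1,3,5-tris(methoxymethoxy)-2-methylbenzene | Cc1c(OCOC)cc(OCOC)cc1OCOC | intermediate
9 | [3-methyl-2,4,6-tris(methoxymethoxy)phenyl]lithium | [Li]c1c(OCOC)cc(OCOC)c(C)c1OCOC | intermediate
10 | [3-methyl-2,4,6-tris(methoxymethoxy)phenyl]methanol | OCc1c(OCOC)cc(OCOC)c(C)c1OCOC | intermediate
11 | 3-methyl-2,4,6-tris(methoxymethoxy)benzyl methanesulfonate | CS(=O)(=O)OCc1c(OCOC)cc(OCOC)c(C)c1OCOC | intermediate
12 | 3-methyl-2,4,6-tris(methoxymethoxy)benzyl bromide | BrCc1c(OCOC)cc(OCOC)c(C)c1OCOC | intermediate
13 | methyllithium | [Li]C | starting material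
14 | lithium methyl(pinacolato)[(3S)-3-(prop-1-en-2-yl)cyclopent-1-en-1-yl]borate | [Li+].C=C(C)[C@H]1CCC([B-]2(C)OC(C)(C)C(C)(C)O2)=C1 | intermediate
15 | 2-[(1R,2R,3S)-1-methyl-2-{[3-methyl-2,4,6-tris(methoxymethoxy)phenyl]methyl}-3-(prop-1-en-2-yl)cyclopentyl]-4,4,5,5-tetramethyl-1,3,2-dioxaborolane | C=C(C)[C@H]1CC[C@](C)(B2OC(C)(C)C(C)(C)O2)[C@@H]1Cc1c(OCOC)cc(OCOC)c(C)c1OCOC | intermediate
16 | (1S,2R,3S)-1-methyl-2-{[3-methyl-2,4,6-tris(methoxymethoxy)phenyl]methyl}-3-(prop-1-en-2-yl)cyclopentan-1-ol | C=C(C)[C@H]1CC[C@](C)(O)[C@@H]1Cc1c(OCOC)cc(OCOC)c(C)c1OCOC | intermediate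
17 | N-methoxy-N,3-dimethylbutanamide | CON(C)C(=O)CC(C)C | starting material
18 | lithium alkoxide/aryllithium formed from 16 (O-lithiated at the carbinol, C-lithiated at the free ring position) | C=C(C)[C@H]1CC[C@](C)(O[Li])[C@@H]1Cc1c(OCOC)c([Li])c(OCOC)c(C)c1OCOC | intermediate
19 | 1-[3-{[(1R,2S,5S)-2-hydroxy-2-methyl-5-(prop-1-en-2-yl)cyclopentyl]methyl}-2,4,6-tris(methoxymethoxy)-5-methylphenyl]-3-methylbutan-1-one | C=C(C)[C@H]1CC[C@](C)(O)[C@@H]1Cc1c(OCOC)c(C(=O)CC(C)C)c(OCOC)c(C)c1OCOC | intermediate
20 | 1-[3-{[(1R,2S,5S)-2-hydroxy-2-methyl-5-(prop-1-en-2-yl)cyclopentyl]methyl}-2,4,6-trihydroxy-5-methylphenyl]-3-methylbutan-1-one | C=C(C)[C@H]1CC[C@](C)(O)[C@@H]1Cc1c(O)c(C(=O)CC(C)C)c(O)c(C)c1O | intermediate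
21 | prenyl acetate (3-methylbut-2-en-1-yl acetate) | CC(C)=CCOC(C)=O | starting material
22 | (6S)-3,5-dihydroxy-4-{[(1R,2S,5S)-2-hydroxy-2-methyl-5-(prop-1-en-2-yl)cyclopentyl]methyl}-6-methyl-2-(3-methylbutanoyl)-6-(3-methylbut-2-en-1-yl)cyclohexa-2,4-dien-1-one | C=C(C)[C@H]1CC[C@](C)(O)[C@@H]1CC1=C(O)[C@](C)(CC=C(C)C)C(=O)C(C(=O)CC(C)C)=C1O | target

Total step count: 10.
Longest linear sequence: 8 steps (7 → 8 → 10 → 12 → 15 → 16 → 19 → 20 → 22; steps 3–10).

Steps most likely to fail

Step 6. The benzylic bromide may ionise and then condense with itself or alkylate a pinacol oxygen faster than the boronate alkene captures it. The electrophile may also discriminate poorly between the two faces of the cyclopentene. The fallback changes the bond-forming logic to a conjugate addition–enolate alkylation followed by carbonyl addition, all known reaction types. It sets out from enolate 3 (generated as in step 1) and bromide 12. After addition of DMPU the enolate is C-benzylated trans to the isopropenyl group to give (2R,3S)-2-{[3-methyl-2,4,6-tris(methoxymethoxy)phenyl]methyl}-3-(prop-1-en-2-yl)cyclopentan-1-one F1. Methylcerium dichloride (MeLi/CeCl3, THF, −78 °C) should then add to the ketone from the face opposite the adjacent benzyl group, which places CH3 trans and OH cis to it. This gives alcohol 16, where the route is rejoined.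

Step 10. The catalyst may discriminate poorly between the faces of a ring carbon that is remote from every existing stereocentre. Alkylation may also compete at the ring carbon carrying the cyclopentylmethyl group, or occur at the substituted terminus of the prenyl unit. The fallback gives up catalyst control and relies on separation of diastereomers. It sets out from 20. Uncatalysed alkylative dearomatisation with prenyl bromide and NaOMe in MeOH at 0 °C should give 22 together with its (6R)-epimer, (6R)-3,5-dihydroxy-4-{[(1R,2S,5S)-2-hydroxy-2-methyl-5-(prop-1-en-2-yl)cyclopentyl]methyl}-6-methyl-2-(3-methylbutanoyl)-6-(3-methylbut-2-en-1-yl)cyclohexa-2,4-dien-1-one F2. The two are separated by preparative HPLC, and the route ends at 22.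

Step 1. Face selection may be weak when an sp2 Grignard reagent adds to the small, flat enone, and O-triflation of the magnesium enolate may be incomplete. The fallback replaces asymmetric catalysis by resolution. It sets out from 1 and 2. The same conjugate addition–triflation run with CuI and no chiral ligand gives racemic 3-(prop-1-en-2-yl)cyclopent-1-en-1-yl trifluoromethanesulfonate F3. Miyaura borylation as in step 2 gives racemic 4,4,5,5-tetramethyl-2-[3-(prop-1-en-2-yl)cyclopent-1-en-1-yl]-1,3,2-dioxaborolane F4. Preparative SFC on a chiral stationary phase then delivers the (S)-enantiomer 6, where the route is rejoined.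

Further compounds

F1 | step 6 | (2R,3S)-2-{[3-methyl-2,4,6-tris(methoxymethoxy)phenyl]methyl}-3-(prop-1-en-2-yl)cyclopentan-1-one | C=C(C)[C@H]1CCC(=O)[C@@H]1Cc1c(OCOC)cc(OCOC)c(C)c1OCOC
F2 | step 10 | (6R)-3,5-dihydroxy-4-{[(1R,2S,5S)-2-hydroxy-2-methyl-5-(prop-1-en-2-yl)cyclopentyl]methyl}-6-methyl-2-(3-methylbutanoyl)-6-(3-methylbut-2-en-1-yl)cyclohexa-2,4-dien-1-one | C=C(C)[C@H]1CC[C@](C)(O)[C@@H]1CC1=C(O)[C@@](C)(CC=C(C)C)C(=O)C(C(=O)CC(C)C)=C1O
F3 | step 1 | racemic 3-(prop-1-en-2-yl)cyclopent-1-en-1-yl trifluoromethanesulfonate | C=C(C)C1CCC(OS(=O)(=O)C(F)(F)F)=C1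
F4 | step 1 | racemic 4,4,5,5-tetramethyl-2-[3-(prop-1-en-2-yl)cyclopent-1-en-1-yl]-1,3,2-dioxaborolane | C=C(C)C1CCC(B2OC(C)(C)C(C)(C)O2)=C1
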